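The route rests on cutting the quinone ring (ring B) of the 2-hydroxy-1,4-naphthoquinone at the bond between the carbonyl carbon C4, which lies next to the alkyl-bearing C3, and the benzo carbon C4a. The four carbons C1–C4 of ring B map onto a squarate ring, and the unsubstituted benzo ring A offers two equivalent ortho positions. A Moore rearrangement of a 4-hydroxy-4-phenylcyclobutenone, carrying the side chain on its C2 and an isopropoxy group on its C3, opens to an aryl dienylketene whose ketene carbon closes onto the phenyl ortho carbon; oxidation gives the fully substituted quinone. The hydroxy dienoic acid, made from geraniol by Sharpless epoxidation, is attached last.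

Key step: step 4

Remark on the chemistry: naphthoquinone numbering is C1(=O) bonded to C8a and C2(OH), C3 bearing the side chain, C4(=O) bonded to C3 and C4a. TBSO stands for tert-butyldimethylsilyloxy. The carbinol centre of the cyclobutenone intermediates is racemic and is erased in step 4. The new carbonyl oxygen in step 2 is assumed to come from water on work-up.

Step 1
Reactants: 1 3-bromo-2,2-dimethylpropan-1-ol
Product: 2 (3-bromo-2,2-dimethylpropoxy)(tert-butyl)dimethylsilane
Conditions: TBSCl, imidazole, DMF, 0 °C → rt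
Reagents that add atoms: tert-butyldimethylsilyl chloride, CC(C)(C)[Si](C)(C)Cl
Why: Imidazole-promoted silyl ether formation at the primary alcohol should be clean because the neopentyl bromide resists substitution by imidazole.

Step 2
Reactants: 2 (3-bromo-2,2-dimethylpropoxy)(tert-butyl)dimethylsilane; 3 diisopropyl squarate
Product: 7 3-[3-(TBSO)-2,2-dimethylpropyl]-4-isopropoxycyclobut-3-ene-1,2-dione, via Grignard reagent 4 (not isolated), via bromomagnesium alkoxide 5 (not isolated), via trifluoroacetate 6 (not isolated)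
Conditions: Mg, I2 (cat.), THF, reflux; add to 3, THF, −78 °C; then (CF3CO)2O, −78 → 0 °C; aq. NaHCO3
Reagents that add atoms: water, O
Why: The neopentyl bromide, which has no β-hydrogen, should form a stable Grignard reagent that adds 1,2 to one squarate carbonyl at −78 °C, and O-trifluoroacetylation followed by ionisation to the alkoxy-stabilised cyclobutenyl cation and hydrolysis with loss of isopropanol is the standard squarate 1,2-addition/rearrangement to a 3-alkyl-4-alkoxycyclobutenedione.

Step 3
Reactants: 7 3-[3-(TBSO)-2,2-dimethylpropyl]-4-isopropoxycyclobut-3-ene-1,2-dione; 8 phenyllithium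
Product: 9 2-[3-(TBSO)-2,2-dimethylpropyl]-4-hydroxy-3-isopropoxy-4-phenylcyclobut-2-en-1-one (racemic)
Conditions: PhLi (in Bu2O), THF, −78 °C; aq. NH4Cl
Reagents that add atoms: none
Why: Chemoselective 1,2-addition of the organolithium to the ketone-like carbonyl next to the isopropoxy-bearing carbon (the other carbonyl is a deactivated vinylogous ester) is the established regiochemistry for 3-alkoxy-4-alkylcyclobutenediones, and the new carbinol centre forms as a racemate that is erased in step 4.

Step 4
Reactants: 9 2-[3-(TBSO)-2,2-dimethylpropyl]-4-hydroxy-3-isopropoxy-4-phenylcyclobut-2-en-1-one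
Product: 13 2-[3-(TBSO)-2,2-dimethylpropyl]-3-isopropoxynaphthalene-1,4-dione, via dienylketene 10 (not isolated), via 8aH-naphthalenone 11 (not isolated), via hydroquinone 12 (not isolated)
Conditions: p-xylene, 138 °C, Ar; then Ag2O, Et2O, rt
Reagents that add atoms: none
Why: Heating should trigger a conrotatory 4π electrocyclic opening of the C1–C4 bond of cyclobutenone 9 in which the donor hydroxyl rotates outward, so that the phenyl group ends cis to the ketene in dienylketene 10. A thermal disrotatory 6π electrocyclisation (ketene C=C, enol C=C and one aromatic C=C) then joins the ketene carbon to the phenyl ortho carbon, which closes the six-membered ring B and creates the C4–C4a bond; dienone 11 tautomerises to hydroquinone 12 and Ag2O dehydrogenates it to quinone 13. This is the Moore rearrangement of 4-aryl-4-hydroxycyclobutenones, the closest known reaction type. No stereocentre survives, because the racemic carbinol carbon and the transient C8a centre both become trigonal. The step needs the ketene to close onto carbon and not be trapped by the hydroxyl, which the outward rotation of the hydroxyl secures; the regiochemistry is fixed because the side chain sits on the ketene-bearing carbon, the isopropoxy group sits next to the carbinol carbon, and the two ortho positions of the phenyl ring are equivalent.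

Step 5
Reactants: 13 2-[3-(TBSO)-2,2-dimethylpropyl]-3-isopropoxynaphthalene-1,4-dione
Product: 14 2-[3-(TBSO)-2,2-dimethylpropyl]-3-hydroxynaphthalene-1,4-dione
Conditions: LiOH·H2O, THF/MeOH/H2O, 40 °C; then 1 M HCl, 0 °C, pH 3
Reagents that add atoms: lithium hydroxide (LiOH), [Li+].[OH-]
Why: Hydroxide (with methoxide as a relay) adds to C2 of the 2-alkoxyquinone and expels the alkoxide (vinylogous ester saponification by addition–elimination), driven by formation of the stabilised hydroxyquinone anion, while the alkyl silyl ether is stable to aqueous base.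

Step 6
Reactants: 14 2-[3-(TBSO)-2,2-dimethylpropyl]-3-hydroxynaphthalene-1,4-dione
Product: 15 2-hydroxy-3-(3-hydroxy-2,2-dimethylpropyl)naphthalene-1,4-dione
Conditions: HF·pyridine, pyridine, THF, 0 °C → rt
Reagents that add atoms: none
Why: Fluoride-driven desilylation of the primary silyl ether with pyridine-buffered HF·pyridine should leave the acidic hydroxyquinone untouched and avoids the strong acid that could cyclise the hydroxyalkyl chain onto the quinone.

Step 7
Reactants: 16 geraniol
Product: 17 (2S,3S)-2,3-epoxygeraniol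
Conditions: Ti(OiPr)4 (cat.), L-(+)-diethyl tartrate (cat.), t-BuOOH, 4 Å MS, CH2Cl2, −20 °C
Reagents that add atoms: tert-butyl hydroperoxide, CC(C)(C)OO
Why: Katsuki–Sharpless asymmetric epoxidation: the Ti–tartrate complex binds the allylic alcohol and delivers oxygen to one face of the 2,3-alkene only (the remote 6,7-alkene is untouched), and L-(+)-diethyl tartrate is the ligand enantiomer that gives the (2S,3S)-epoxide of geraniol, so both new centres are set by reagent control.

Step 8
Reactants: 17 (2S,3S)-2,3-epoxygeraniol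
Product: 19 (S)-linalool, via epoxy iodide 18 (not isolated)
Conditions: PPh3, I2, imidazole, Et2O/MeCN, 0 °C; filter, concentrate; then Zn dust, EtOH, 70 °C
Reagents that add atoms: none
Why: Appel-type iodination of the primary alcohol followed by zinc insertion into the C–I bond and β-elimination of the epoxide oxygen (reductive opening of a 2,3-epoxy iodide) should give the tertiary allylic alcohol, and since no bond to the carbinol carbon is broken its S configuration is carried over from C3 of the epoxide.

Step 9
Reactants: 19 (S)-linalool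
Product: 20 (2E,6S)-6-hydroxy-2,6-dimethylocta-2,7-dienal
Conditions: SeO2, 1,4-dioxane, 80 °C
Reagents that add atoms: selenium dioxide (SeO2), O=[Se]=O
Why: Riley allylic oxidation with SeO2 (ene reaction then [2,3]-sigmatropic shift, twice) attacks the E-methyl group of the trisubstituted alkene and gives the E-enal, while the vinyl group has no allylic hydrogen (C6 is quaternary) and the tertiary alcohol cannot be oxidised.

Step 10
Reactants: 20 (2E,6S)-6-hydroxy-2,6-dimethylocta-2,7-dienal
Product: 21 (2E,6S)-6-hydroxy-2,6-dimethylocta-2,7-dienoic acid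
Conditions: NaClO2, NaH2PO4, 2-methyl-2-butene, t-BuOH/H2O, 0 °C → rt
Reagents that add atoms: sodium chlorite (NaClO2), [Na+].[O-]Cl=O
Why: Pinnick oxidation converts the enal into the acid without touching the alkenes or the alkene geometry, since 2-methyl-2-butene scavenges the HOCl formed.

Step 11
Reactants: 21 (2E,6S)-6-hydroxy-2,6-dimethylocta-2,7-dienoic acid; 15 2-hydroxy-3-(3-hydroxy-2,2-dimethylpropyl)naphthalene-1,4-dione
Product: 23 3-(3-hydroxy-1,4-dioxo-1,4-dihydronaphthalen-2-yl)-2,2-dimethylpropyl (2E,6S)-6-hydroxy-2,6-dimethylocta-2,7-dienoate (CNP0111177.1), via mixed anhydride 22 (not isolated)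
Conditions: 21, 2,4,6-trichlorobenzoyl chloride, Et3N, THF, 0 °C → rt; then 15, DMAP, toluene, rt; aq. NaHCO3
Reagents that add atoms: none
Why: Yamaguchi esterification: DMAP opens the mixed anhydride at the unhindered enoyl carbonyl and the acylpyridinium acylates the primary neopentyl hydroxyl, while the tertiary allylic alcohol is too hindered and the acidic enol, present as its ammonium salt, gives at most a labile enol ester that passes its acyl group on or is cleaved on bicarbonate work-up.

Compound list
1 | 3-bromo-2,2-dimethylpropan-1-ol | OCC(C)(C)CBr | starting material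
2 | (3-bromo-2,2-dimethylpropoxy)(tert-butyl)dimethylsilane | CC(C)(C)[Si](C)(C)OCC(C)(C)CBr | intermediate
3 | diisopropyl squarate (3,4-diisopropoxycyclobut-3-ene-1,2-dione) | CC(C)OC1=C(OC(C)C)C(=O)C1=O | starting material
4 | [3-(TBSO)-2,2-dimethylpropyl]magnesium bromide | CC(C)(C)[Si](C)(C)OCC(C)(C)C[Mg]Br | intermediate
5 | bromomagnesium alkoxide of 4-[3-(TBSO)-2,2-dimethylpropyl]-4-hydroxy-2,3-diisopropoxycyclobut-2-en-1-one (racemic) | CC(C)OC1=C(OC(C)C)C(O[Mg]Br)(CC(C)(C)CO[Si](C)(C)C(C)(C)C)C1=O | intermediate
6 | 1-[3-(TBSO)-2,2-dimethylpropyl]-2,3-diisopropoxy-4-oxocyclobut-2-en-1-yl trifluoroacetate (racemic) | CC(C)OC1=C(OC(C)C)C(OC(=O)C(F)(F)F)(CC(C)(C)CO[Si](C)(C)C(C)(C)C)C1=O | intermediate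
7 | 3-[3-(TBSO)-2,2-dimethylpropyl]-4-isopropoxycyclobut-3-ene-1,2-dione | CC(C)OC1=C(CC(C)(C)CO[Si](C)(C)C(C)(C)C)C(=O)C1=O | intermediate
8 | phenyllithium | [Li]c1ccccc1 | starting material
9 | 2-[3-(TBSO)-2,2-dimethylpropyl]-4-hydroxy-3-isopropoxy-4-phenylcyclobut-2-en-1-one (racemic) | O=C1C(CC(C)(C)CO[Si](C)(C)C(C)(C)C)=C(OC(C)C)C1(O)c1ccccc1 | intermediate
10 | (3Z)-2-[3-(TBSO)-2,2-dimethylpropyl]-4-hydroxy-3-isopropoxy-4-phenylbuta-1,3-dien-1-one (dienylketene, phenyl cis to the ketene) | O=C=C(CC(C)(C)CO[Si](C)(C)C(C)(C)C)/C(OC(C)C)=C(/O)c1ccccc1 | intermediate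
11 | 2-[3-(TBSO)-2,2-dimethylpropyl]-4-hydroxy-3-isopropoxy-8aH-naphthalen-1-one (racemic) | O=C1C(CC(C)(C)CO[Si](C)(C)C(C)(C)C)=C(OC(C)C)C(O)=C2C=CC=CC12 | intermediate
12 | 2-[3-(TBSO)-2,2-dimethylpropyl]-3-isopropoxynaphthalene-1,4-diol | Oc1c(CC(C)(C)CO[Si](C)(C)C(C)(C)C)c(OC(C)C)c(O)c2ccccc12 | intermediate
13 | 2-[3-(TBSO)-2,2-dimethylpropyl]-3-isopropoxynaphthalene-1,4-dione | O=C1C(CC(C)(C)CO[Si](C)(C)C(C)(C)C)=C(OC(C)C)C(=O)c2ccccc12 | intermediate
14 | 2-[3-(TBSO)-2,2-dimethylpropyl]-3-hydroxynaphthalene-1,4-dione | O=C1C(CC(C)(C)CO[Si](C)(C)C(C)(C)C)=C(O)C(=O)c2ccccc12 | intermediate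
15 | 2-hydroxy-3-(3-hydroxy-2,2-dimethylpropyl)naphthalene-1,4-dione | O=C1C(CC(C)(C)CO)=C(O)C(=O)c2ccccc12 | intermediate
16 | geraniol, (2E)-3,7-dimethylocta-2,6-dien-1-ol | CC(C)=CCC/C(C)=C/CO | starting material
17 | (2S,3S)-2,3-epoxygeraniol, [(2S,3S)-3-methyl-3-(4-methylpent-3-en-1-yl)oxiran-2-yl]methanol | CC(C)=CCC[C@]1(C)O[C@H]1CO | intermediate
18 | (2R,3S)-2-(iodomethyl)-3-methyl-3-(4-methylpent-3-en-1-yl)oxirane (same spatial arrangement as 17) | CC(C)=CCC[C@]1(C)O[C@H]1CI | intermediate
19 | (S)-linalool, (3S)-3,7-dimethylocta-1,6-dien-3-ol | C=C[C@@](C)(O)CCC=C(C)C | intermediate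
20 | (2E,6S)-6-hydroxy-2,6-dimethylocta-2,7-dienal | C=C[C@@](C)(O)CC/C=C(\C)C=O | intermediate
21 | (2E,6S)-6-hydroxy-2,6-dimethylocta-2,7-dienoic acid | C=C[C@@](C)(O)CC/C=C(\C)C(=O)O | intermediate
22 | (2E,6S)-6-hydroxy-2,6-dimethylocta-2,7-dienoic 2,4,6-trichlorobenzoic anhydride | C=C[C@@](C)(O)CC/C=C(\C)C(=O)OC(=O)c1c(Cl)cc(Cl)cc1Cl | intermediate
23 | 3-(3-hydroxy-1,4-dioxo-1,4-dihydronaphthalen-2-yl)-2,2-dimethylpropyl (2E,6S)-6-hydroxy-2,6-dimethylocta-2,7-dienoate | C=C[C@@](C)(O)CC/C=C(\C)C(=O)OCC(C)(C)CC1=C(O)C(=O)c2ccccc2C1=O | target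

Total step count: 11 steps.
Longest linear sequence: 7 steps (steps 1–6 and 11); the acid branch (steps 7–10) joins in step 11.

Steps most likely to fail

Step 4. On heating, the free hydroxyl may rotate inward in part or add to the ketene, so that lactonisation competes with the electrocyclic closure; the air-sensitive hydroquinone may also degrade before it is oxidised. The fallback blocks the hydroxyl before the ring opening. It sets out from 9, which is silylated at the tertiary hydroxyl (TESOTf, 2,6-lutidine, CH2Cl2, −78 °C) to give 2-[3-(TBSO)-2,2-dimethylpropyl]-3-isopropoxy-4-phenyl-4-(triethylsilyloxy)cyclobut-2-en-1-one F1. Thermolysis of this ether (p-xylene, 138 °C) should give the mono-silylated hydroquinone 2-[3-(TBSO)-2,2-dimethylpropyl]-3-isopropoxy-4-(triethylsilyloxy)naphthalen-1-ol F2, which is stable to air. Oxidation with PhI(OAc)2 in MeCN/H2O at 0 °C removes the aryl silyl group and returns to the route at 13.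

Step 9. The allylic oxidation may stall at the alcohol stage or run on, may lose regioselectivity between the allylic positions, and the tertiary allylic alcohol may ionise and transpose under the warm, acidic conditions. The fallback builds the enoate by olefination instead of oxidation. It sets out from 19: ozonolysis limited to the electron-rich trisubstituted alkene (O3, one equivalent, CH2Cl2/MeOH, −78 °C; Me2S) should give the lactol (5S)-5-ethenyl-5-methyloxolan-2-ol F3. A Wittig reaction of its open hydroxy aldehyde form with ethyl 2-(triphenylphosphoranylidene)propanoate (toluene, 80 °C) should give the E-enoate, ethyl (2E,6S)-6-hydroxy-2,6-dimethylocta-2,7-dienoate F4. Saponification (LiOH, THF/H2O) returns to the route at 21, so step 10 is bypassed as well.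

Step 11. Acylation may take place at the acidic enol oxygen instead of the hindered neopentyl hydroxyl, or activation may drive cyclisation of the hydroxyalkyl chain onto the quinone. The fallback changes the order of deprotection so that the enol oxygen stays masked during the esterification. It sets out from 13: desilylation (HF·pyridine, pyridine, THF) gives 2-(3-hydroxy-2,2-dimethylpropyl)-3-isopropoxynaphthalene-1,4-dione F5. Yamaguchi esterification with mixed anhydride 22, made from 21 as in step 11, gives 3-(3-isopropoxy-1,4-dioxo-1,4-dihydronaphthalen-2-yl)-2,2-dimethylpropyl (2E,6S)-6-hydroxy-2,6-dimethylocta-2,7-dienoate F6. Selective addition–elimination at the vinylogous ester (LiOH, THF/H2O, 0 °C; the hindered neopentyl enoate should react much more slowly) returns to the route at 23.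

Further compounds
F1 | step 4 | 2-[3-(TBSO)-2,2-dimethylpropyl]-3-isopropoxy-4-phenyl-4-(triethylsilyloxy)cyclobut-2-en-1-one (racemic) | O=C1C(CC(C)(C)CO[Si](C)(C)C(C)(C)C)=C(OC(C)C)C1(O[Si](CC)(CC)CC)c1ccccc1
F2 | step 4 | 2-[3-(TBSO)-2,2-dimethylpropyl]-3-isopropoxy-4-(triethylsilyloxy)naphthalen-1-ol | Oc1c(CC(C)(C)CO[Si](C)(C)C(C)(C)C)c(OC(C)C)c(O[Si](CC)(CC)CC)c2ccccc12
F3 | step 9 | (5S)-5-ethenyl-5-methyloxolan-2-ol (anomer mixture) | OC1CC[C@@](C)(C=C)O1
F4 | step 9 | ethyl (2E,6S)-6-hydroxy-2,6-dimethylocta-2,7-dienoate | C=C[C@@](C)(O)CC/C=C(\C)C(=O)OCC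
F5 | step 11 | 2-(3-hydroxy-2,2-dimethylpropyl)-3-isopropoxynaphthalene-1,4-dione | O=C1C(CC(C)(C)CO)=C(OC(C)C)C(=O)c2ccccc12
F6 | step 11 | 3-(3-isopropoxy-1,4-dioxo-1,4-dihydronaphthalen-2-yl)-2,2-dimethylpropyl (2E,6S)-6-hydroxy-2,6-dimethylocta-2,7-dienoate | C=C[C@@](C)(O)CC/C=C(\C)C(=O)OCC(C)(C)CC1=C(OC(C)C)C(=O)c2ccccc2C1=O
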